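**Remarks on the chemistry.** Carotenoid numbering is used throughout (ring A = C1–C6, chain = C7–C15 and C15'–C7', ring B = C1'–C5'; C6' is the ring B carbonyl). TBS = tert-butyldimethylsilyl, TBDPS = tert-butyldiphenylsilyl. The target is drawn as the hydrogen-bonded enol of its 1,3-diketone; the diketone formed in step 24 is assumed to adopt this tautomer by itself. Compounds 1, 13, 19 and 31 are taken as commercial.

## Analysis of the target

Compound 39 is a C40 carotenoid. Its chain has eight conjugated all-E double bonds (C9 to C9'). On the left it ends in a C7≡C8 triple bond on the tetrasubstituted C5=C6 alkene of ring A. On the right it ends in the Z-configured, chelated enol (C8'–OH) of a 1,3-diketone whose other carbonyl, C6', sits on ring B.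

Ring A is a cyclohexene with a trans-3,4-diol (3S,4S); the C4 hydroxyl is allylic. Ring B is a cyclopentane with a secondary hydroxyl at C3' (S) and a quaternary carbon C5' (R). C5' carries a methyl group and the acyl carbon C6', lies between the gem-dimethyl carbon C1' and C4'H2, and has the C3' hydroxyl trans to its acyl group.

The two pairs of stereocentres are more than twenty bonds apart, so neither can control the other and each ring must bring its own absolute configuration. Sensitive points are:

- the polyene (light, acid, oxidants);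
- the 9E double bond next to the alkyne, which is prone to stereomutation;
- the ionisable allylic C4–O bond;
- the acidic diketone, which is open to retro-Claisen cleavage;
- the neopentyl, doubly flanked carbonyl C6'.

The hardest single element is C5': an all-carbon quaternary stereocentre next to another fully substituted carbon is not readily made by asymmetric C–C bond formation. The plan rests on one observation. The five carbons of ring B, its three methyl groups and C6' form the skeleton of (1R,3S)-camphoric acid 1 (C5' = its quaternary C1, C1' = its C2, C6' = its tertiary carboxyl carbon). Acid 1 has one carbon too many, the secondary carboxyl on C2', and C5' already has the required configuration there.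

## Retrosynthetic reasoning

**39 from 38.** The last operation only removes silyl groups (two TBS ethers on ring A, one TBDPS ether on ring B). The diketone needs no protection because it is created one step earlier.

**38 from 37, and 37 from 35 and 12 (C6'–C7' bond).** With C6' taken back to the alcohol level, the C6'–C7' bond is cut as an aldol. This cut separates ring B, with both its stereocentres, from the whole polyene. Aldehyde 12 cannot enolise and ketone 35 has only one kinetically acidic site, the C7' methyl, so the union has no regiochemical choice. The acidic diketone then exists for one step only. The forward reaction must add a polyenone enolate to a very hindered aldehyde and then oxidise the carbinol.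

**35 from 27 and 33; 33 from 30 and 31 (C11=C12 and C11'=C12').** The symmetrical dialdehyde 31 supplies C12 to C12' with three E double bonds in place. The small C5 salt 30 is attached first, so the valuable ring A salt 27 later meets a mono-aldehyde in equimolar amounts. Salt 30 comes from enynol 19 through hydroxy enone 28, so one C6 building block serves both ends of the chain.

**27 back to 22, and 22 from 18 and 19 (C4 centre, then C6–C7 bond).** The C4 stereocentre is set by reduction of enynone 22 under control of the neighbouring C3 silyloxy group (22 → 23), followed by protecting-group and leaving-group adjustment (24, 25, 27). Cutting C6–C7 in 22 leads to the vinylogous ester 18 and the acetylide of 19. The forward addition–transposition installs the C5=C6 double bond and the C4 carbonyl in one operation and needs no separate dehydration.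

**18 back to 13.** The C3 centre comes from enantioselective reduction of the only unhindered ketone of 16. The C4 oxygen of 16 is introduced by epoxidation and isomerisation of ketoisophorone 13 (via 15).

**12 back to 5.** The C3' oxygen is introduced by hydroboration of the C2'=C3' alkene in 7. The fully substituted C1' directs boron to C3', and the silyloxymethyl group on C5' directs it to the correct face. Two silyl groups of different acid lability (10) allow C6' to be freed (11) and oxidised (12). Alkene 7 comes from ester 5 through alcohol 6.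

**5 from 3 (key disconnection), and 3 from 1.** Retrosynthetically a carboxyl group is added to C2' of 5, which gives the mono-ester 3 and hence camphoric acid 1. The ring–carboxyl bond is the only bond that separates ring B from the chiral-pool skeleton. Cleaving it turns the C5' problem into a purchase and leaves the alkene where oxygen is needed. The two carboxyls of 1 are told apart by hindrance (diester 2, selective saponification to 3).

## Alternatives that were turned down

**Alternative 1: double Stille coupling.**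
- Disconnection: the two sp2–sp2 single bonds C10–C11 and C10'–C11'. This gives a central bis-stannylated pentaene A2 (C11 to C11'), the ring A iodo-enyne A3 and the ring B iodo-dienolone A4.
- Forward key step: two successive Stille couplings under zerovalent palladium catalysis with a weakly binding arsine ligand, giving the tris-silyl ether A1.
- For it: the couplings are stereoretentive, so every double-bond geometry is fixed in the fragments. This is a real advantage at the 9,10 bond, where the Wittig reaction of 27 can leak to Z. It is also more convergent and runs under neutral conditions.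
- Against it: the two identical C–Sn ends of A2 must be differentiated, so mono- and double coupling compete. A4 combines a vinyl iodide with an acidic, chelating diketone that can bind palladium and is hard to obtain as one isomer. Polyenyl stannanes protodestannylate easily, and tin residues must be removed from a polyene.
- Comparison: this alternative is stronger on geometry and convergence. It does not address C5', since A4 still needs ring B from some source. The chosen plan provides C5' from the chiral pool in three steps and builds the chain from the commercial unit 31 by carbonyl olefination without tin.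

**Alternative 2: Sonogashira coupling at C6–C7.**
- Disconnection: the sp2–sp bond C6–C7, giving the ring A enol triflate A6 and enynol 19.
- Forward key step: Sonogashira coupling (zerovalent palladium, a monovalent copper co-catalyst, an amine) to give A5, which is the same compound as 25.
- For it: one step from A6, the E geometry of 19 is untouched and no acid is used.
- Against it: A6 must come from a cyclohexanone carrying both silyloxy groups, so three stereocentres (C3, C4, C5) have to be set although C5 is then flattened. Enolisation toward C5 places the C4 silyloxy group β to the carbonyl and invites β-elimination. Oxidative addition into a tetrasubstituted triflate between a gem-dimethyl carbon and a methyl-bearing carbon is slow.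
- Comparison: it would be shorter than the sequence 18 → 25 if A6 were at hand, and it avoids the acid-induced transposition. The chosen route reaches the same compound 25 by carrying the C4 oxygen as a carbonyl and setting its configuration afterwards. Ring B is again left unsolved by this alternative.

**Alternative 3: central C15=C15' Wittig union.**
- Disconnection: the central double bond, giving the left C20 phosphonium salt A8 and the right C20 trienal A9, whose diketone is held as a silyl enol ether.
- Forward key step: Wittig condensation and equilibration to all-E, giving the tetrakis-silyl compound A7.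
- For it: it is the most convergent plan. The central disubstituted double bond is the least hindered place to join, its Z isomer is the easiest to isomerise, and no dialdehyde has to be mono-olefinated.
- Against it: each half needs its own chain extension to C20, whereas 31 delivers ten carbons and three E double bonds in one piece. A9 must carry a hydrolytically labile, regiochemically ambiguous silyl enol ether through several steps. Equilibration of a 7,8-didehydro polyene puts the 9,10 geometry at risk.
- Comparison: it is better on convergence and on the statistical problem of step 21. The chosen route has fewer chain-building steps and forms the diketone only in the penultimate step. The origin of C5' is not touched by this alternative.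

Key step: step 3

## Route

Step 1
Reactants: 1 (1R,3S)-camphoric acid
Product: 2 dimethyl (1R,3S)-1,2,2-trimethylcyclopentane-1,3-dicarboxylate
Conditions: MeI (3 equiv), K2CO3 (3 equiv), DMF, rt
Reagents that add atoms: iodomethane, CI
Why: Carboxylate O-alkylation (SN2 on iodomethane) is insensitive to the hindrance at the tertiary carboxyl, which resists Fischer esterification, so both acids are esterified; no stereocentre is touched.

Step 2
Reactants: 2 dimethyl (1R,3S)-1,2,2-trimethylcyclopentane-1,3-dicarboxylate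
Product: 3 (1S,3R)-3-(methoxycarbonyl)-2,2,3-trimethylcyclopentane-1-carboxylic acid
Conditions: KOH (1.1 equiv), MeOH/H2O, reflux; then aq. HCl
Reagents that add atoms: potassium hydroxide, [K+].[OH-]
Why: Saponification (addition–elimination at the acyl carbon) reaches only the secondary ester, because the tertiary ester on the quaternary carbon next to the gem-dimethyl carbon is shielded from hydroxide; epimerisation α to the secondary carboxyl would be harmless since that centre is erased in step 3.

Step 3
Reactants: 3 (1S,3R)-3-(methoxycarbonyl)-2,2,3-trimethylcyclopentane-1-carboxylic acid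
Product: 5 methyl (1R)-1,2,2-trimethylcyclopent-3-ene-1-carboxylate, via lead carboxylate 4 (not isolated)
Conditions: Pb(OAc)4 (1.5 equiv), Cu(OAc)2·H2O (0.1 equiv), pyridine (1 equiv), benzene, 80 °C, N2
Reagents that add atoms: none
Why: Kochi oxidative decarboxylation: the free acid exchanges for acetate on tetravalent lead to give 4, whose Pb–O bond homolyses on heating, and loss of CO2 from the acyloxy radical leaves a secondary radical at C2'. Divalent copper captures this radical faster than tetravalent lead can oxidise it and converts it, through an alkylcopper intermediate, into the alkene by loss of a β-hydrogen; the monovalent copper formed is reoxidised by lead, so the chain continues. The closest known reaction type is the conversion of secondary cycloalkanecarboxylic acids into cycloalkenes by lead tetraacetate with Cu(OAc)2. No ring is closed and no stereocentre is formed; the C2' centre is erased and the quaternary C5' centre, which cannot epimerise, is carried through unchanged. Three selectivities are needed: only the free secondary carboxyl can bind lead, so the tertiary ester is untouched; the only β-hydrogens are on C3', because C1' is fully substituted, so a single alkene (C2'=C3') can form; and a free cation at C2', which would invite a 1,2-methyl shift from C1' or capture by acetate, is avoided by the copper pathway.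

Step 4
Reactants: 5 methyl (1R)-1,2,2-trimethylcyclopent-3-ene-1-carboxylate
Product: 6 [(1R)-1,2,2-trimethylcyclopent-3-en-1-yl]methanol
Conditions: LiAlH4, Et2O, 0 °C → reflux
Reagents that add atoms: none
Why: Hydride reduction of the hindered neopentyl ester to the primary alcohol; the isolated alkene and the quaternary centre are inert to LiAlH4.

Step 5
Reactants: 6 [(1R)-1,2,2-trimethylcyclopent-3-en-1-yl]methanol
Product: 7 tert-butyldimethyl{[(1R)-1,2,2-trimethylcyclopent-3-en-1-yl]methoxy}silane
Conditions: TBSCl, imidazole, DMF, rt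
Reagents that add atoms: tert-butyldimethylsilyl chloride, CC(C)(C)[Si](C)(C)Cl
Why: Standard silylation of a primary alcohol; the silyloxymethyl group becomes the larger of the two substituents on C5' and serves as the steering group for step 6.

Step 6
Reactants: 7 tert-butyldimethyl{[(1R)-1,2,2-trimethylcyclopent-3-en-1-yl]methoxy}silane
Product: 9 (1S,3R)-3-[(TBS-oxy)methyl]-3,4,4-trimethylcyclopentan-1-ol, via alkylborane 8 (not isolated)
Conditions: 9-BBN (1.5 equiv), THF, 0 → 65 °C; then NaOH, H2O2, 0 °C → rt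
Reagents that add atoms: hydrogen peroxide, OO
Why: Hydroboration–oxidation: the bulky borane adds syn across C2'=C3' with boron on C3', away from the neopentyl C2', and from the face anti to the silyloxymethyl group on C5', the only element that distinguishes the two faces; oxidation with retention should give the (3'S)-alcohol trans to C6'.

Step 7
Reactants: 9 (1S,3R)-3-[(TBS-oxy)methyl]-3,4,4-trimethylcyclopentan-1-ol
Product: 10 tert-butyl{[(1S,3R)-3-[(TBS-oxy)methyl]-3,4,4-trimethylcyclopentyl]oxy}diphenylsilane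
Conditions: TBDPSCl, imidazole, DMAP (cat.), DMF, 40 °C
Reagents that add atoms: tert-butyldiphenylsilyl chloride, CC(C)(C)[Si](Cl)(c1ccccc1)c1ccccc1
Why: Silylation of the secondary alcohol with the acid-stable TBDPS group, chosen so that the primary TBS ether can be cleaved in its presence.

Step 8
Reactants: 10 tert-butyl{[(1S,3R)-3-[(TBS-oxy)methyl]-3,4,4-trimethylcyclopentyl]oxy}diphenylsilane
Product: 11 [(1R,4S)-4-(TBDPS-oxy)-1,2,2-trimethylcyclopentyl]methanol
Conditions: camphorsulfonic acid (0.1 equiv), MeOH/CH2Cl2, 0 °C → rt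
Reagents that add atoms: none
Why: Acid-catalysed methanolysis cleaves the primary TBS ether far faster than the secondary TBDPS ether, which follows from the known difference in acid lability of the two silyl groups.

Step 9
Reactants: 11 [(1R,4S)-4-(TBDPS-oxy)-1,2,2-trimethylcyclopentyl]methanol
Product: 12 (1R,4S)-4-(TBDPS-oxy)-1,2,2-trimethylcyclopentane-1-carbaldehyde
Conditions: Dess–Martin periodinane, NaHCO3, CH2Cl2, rt
Reagents that add atoms: none
Why: Dess–Martin oxidation of the neopentyl primary alcohol; the aldehyde has no α-hydrogen, so it can neither enolise nor epimerise.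

Step 10
Reactants: 13 ketoisophorone (2,6,6-trimethylcyclohex-2-ene-1,4-dione)
Product: 15 2-hydroxy-3,5,5-trimethylcyclohex-2-ene-1,4-dione, via epoxide 14 (not isolated)
Conditions: H2O2 (30% aq.), NaOH (cat.), MeOH, 0–10 °C; then aq. NaOH, 40 °C; then aq. HCl
Reagents that add atoms: hydrogen peroxide, OO
Why: Weitz–Scheffer epoxidation of the electron-poor ene-dione, then base-induced opening of the oxirane by loss of the epoxide hydrogen α to the unhindered carbonyl (E1cB) gives the enolised 1,2-dione and so places the future C4 oxygen; no stereocentre survives the step.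

Step 11
Reactants: 15 2-hydroxy-3,5,5-trimethylcyclohex-2-ene-1,4-dione
Product: 16 2-methoxy-3,5,5-trimethylcyclohex-2-ene-1,4-dione
Conditions: Me2SO4, K2CO3, acetone, reflux
Reagents that add atoms: dimethyl sulfate, COS(=O)(=O)OC
Why: O-Alkylation of the acidic diosphenol with a hard methylating agent gives the methyl enol ether; this turns the hindered carbonyl into a vinylogous ester and leaves the other carbonyl as the only reactive ketone.

Step 12
Reactants: 16 2-methoxy-3,5,5-trimethylcyclohex-2-ene-1,4-dione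
Product: 17 (4S)-4-hydroxy-3-methoxy-2,6,6-trimethylcyclohex-2-en-1-one
Conditions: (R)-2-methyl-CBS-oxazaborolidine (0.2 equiv), BH3·SMe2 (0.7 equiv), THF, −20 °C; MeOH, then aqueous work-up
Reagents that add atoms: none
Why: Corey–Bakshi–Shibata reduction: borane is delivered within the oxazaborolidine complex to the unhindered ketone, with the alkenyl carbon as the large and the methylene as the small substituent, which with the (R)-catalyst should give the (S)-carbinol (C3); the vinylogous ester carbonyl, flanked by the gem-dimethyl carbon and deactivated by the methoxy group, is not reduced.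

Step 13
Reactants: 17 (4S)-4-hydroxy-3-methoxy-2,6,6-trimethylcyclohex-2-en-1-one
Product: 18 (4S)-4-(TBS-oxy)-3-methoxy-2,6,6-trimethylcyclohex-2-en-1-one
Conditions: TBSCl, imidazole, DMF, rt
Reagents that add atoms: tert-butyldimethylsilyl chloride, CC(C)(C)[Si](C)(C)Cl
Why: Standard silylation of the secondary alcohol; the bulky ether protects C3–OH from the organolithium reagent and later acts as the control element in step 15.

Step 14
Reactants: 18 (4S)-4-(TBS-oxy)-3-methoxy-2,6,6-trimethylcyclohex-2-en-1-one; 19 (2E)-3-methylpent-2-en-4-yn-1-ol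
Product: 22 (6S)-6-(TBS-oxy)-3-[(3E)-5-hydroxy-3-methylpent-3-en-1-yn-1-yl]-2,4,4-trimethylcyclohex-2-en-1-one, via dilithio enynolate 20 (not isolated), via tertiary alcohol adduct 21 (not isolated)
Conditions: 19 (1.5 equiv), n-BuLi (3.0 equiv), THF, −78 → 0 °C; then 18, −78 → 0 °C; then 1 M HCl, THF, 0 °C
Reagents that add atoms: water, O
Why: Stork–Danheiser sequence: the acetylide end of 20 adds 1,2 to the vinylogous ester carbonyl, then acid ionises the tertiary alcohol, water adds to the oxocarbenium carbon C4 and methanol is lost, which gives the C4 ketone and the C5=C6 double bond at once; the E enyne geometry comes from 19, the C3 centre is not involved, and dilute acid at 0 °C should spare the secondary silyl ether.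

Step 15
Reactants: 22 (6S)-6-(TBS-oxy)-3-[(3E)-5-hydroxy-3-methylpent-3-en-1-yn-1-yl]-2,4,4-trimethylcyclohex-2-en-1-one
Product: 23 (1S,6S)-6-(TBS-oxy)-3-[(3E)-5-hydroxy-3-methylpent-3-en-1-yn-1-yl]-2,4,4-trimethylcyclohex-2-en-1-ol
Conditions: NaBH4, CeCl3·7H2O, MeOH, −40 °C
Reagents that add atoms: none
Why: Luche reduction (1,2-selective): with the silyloxy group pseudo-equatorial, axial hydride delivery to the enone carbonyl gives the pseudo-equatorial C4 alcohol trans to the C3 silyloxy group, that is (4S).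

Step 16
Reactants: 23 (1S,6S)-6-(TBS-oxy)-3-[(3E)-5-hydroxy-3-methylpent-3-en-1-yn-1-yl]-2,4,4-trimethylcyclohex-2-en-1-ol
Product: 24 tert-butyl({(2E)-5-[(3S,4S)-3,4-bis(TBS-oxy)-2,6,6-trimethylcyclohex-1-en-1-yl]-3-methylpent-2-en-4-yn-1-yl}oxy)dimethylsilane
Conditions: TBSOTf (2.5 equiv), 2,6-lutidine, CH2Cl2, −78 → 0 °C
Reagents that add atoms: tert-butyldimethylsilyl trifluoromethanesulfonate, CC(C)(C)[Si](C)(C)OS(=O)(=O)C(F)(F)F
Why: The silyl triflate with a hindered base silylates both the primary and the hindered secondary allylic alcohol, with no free acid that could ionise the C4–O bond.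

Step 17
Reactants: 24 tert-butyl({(2E)-5-[(3S,4S)-3,4-bis(TBS-oxy)-2,6,6-trimethylcyclohex-1-en-1-yl]-3-methylpent-2-en-4-yn-1-yl}oxy)dimethylsilane
Product: 25 (2E)-5-[(3S,4S)-3,4-bis(TBS-oxy)-2,6,6-trimethylcyclohex-1-en-1-yl]-3-methylpent-2-en-4-yn-1-ol
Conditions: HF·pyridine, pyridine, THF, 0 °C
Reagents that add atoms: none
Why: Buffered HF·pyridine removes the unhindered primary allylic TBS ether selectively; the two secondary ethers on ring A react much more slowly for steric reasons.

Step 18
Reactants: 25 (2E)-5-[(3S,4S)-3,4-bis(TBS-oxy)-2,6,6-trimethylcyclohex-1-en-1-yl]-3-methylpent-2-en-4-yn-1-ol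
Product: 27 {(2E)-5-[(3S,4S)-3,4-bis(TBS-oxy)-2,6,6-trimethylcyclohex-1-en-1-yl]-3-methylpent-2-en-4-yn-1-yl}triphenylphosphonium bromide, via allylic bromide 26 (not isolated)
Conditions: CBr4, PPh3 (1.1 equiv), CH2Cl2, −20 °C; then PPh3 (1.2 equiv), rt
Reagents that add atoms: carbon tetrabromide, BrC(Br)(Br)Br; triphenylphosphine, c1ccc(cc1)P(c1ccccc1)c1ccccc1
Why: Appel bromination of the primary allylic alcohol under neutral conditions (SN2 on the alkoxyphosphonium ion), followed in the same flask by SN2 quaternisation of the allylic bromide by the excess phosphine.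

Step 19
Reactants: 19 (2E)-3-methylpent-2-en-4-yn-1-ol
Product: 28 (3E)-5-hydroxy-3-methylpent-3-en-2-one
Conditions: NaAuCl4·2H2O (2 mol%), MeOH/H2O (10:1), 65 °C
Reagents that add atoms: water, O
Why: Gold-catalysed Markovnikov hydration of the terminal alkyne gives the methyl ketone; the E geometry keeps the hydroxyl away from the activated alkyne, and the conjugated E enone is the stable isomer.

Step 20
Reactants: 28 (3E)-5-hydroxy-3-methylpent-3-en-2-one
Product: 30 [(2E)-3-methyl-4-oxopent-2-en-1-yl]triphenylphosphonium bromide, via allylic bromide 29 (not isolated)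
Conditions: CBr4, PPh3 (1.1 equiv), CH2Cl2, 0 °C; then PPh3 (1.2 equiv), rt
Reagents that add atoms: carbon tetrabromide, BrC(Br)(Br)Br; triphenylphosphine, c1ccc(cc1)P(c1ccccc1)c1ccccc1
Why: Appel bromination of the primary allylic alcohol, then quaternisation of the reactive γ-bromo enone by triphenylphosphine; the simple ketone does not react under these conditions.

Step 21
Reactants: 30 [(2E)-3-methyl-4-oxopent-2-en-1-yl]triphenylphosphonium bromide; 31 (2E,4E,6E)-2,7-dimethylocta-2,4,6-trienedial
Product: 33 (2E,4E,6E,8E,10E)-2,7,11-trimethyl-12-oxotrideca-2,4,6,8,10-pentaenal, via ylide 32 (not isolated)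
Conditions: 30, 2 M NaOH/CH2Cl2, 0 °C; then 31 (3 equiv), CH2Cl2, rt
Reagents that add atoms: none
Why: Wittig reaction of the acyl-stabilised (vinylogous) ylide, which is formed with aqueous hydroxide and used without excess base, so ketone and aldehydes see no strong base; the excess of 31 suppresses double olefination, and the stabilised ylide should give the E alkene at C11'=C12'.

Step 22
Reactants: 27 {(2E)-5-[(3S,4S)-3,4-bis(TBS-oxy)-2,6,6-trimethylcyclohex-1-en-1-yl]-3-methylpent-2-en-4-yn-1-yl}triphenylphosphonium bromide; 33 (2E,4E,6E,8E,10E)-2,7,11-trimethyl-12-oxotrideca-2,4,6,8,10-pentaenal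
Product: 35 (3E,5E,7E,9E,11E,13E,15E)-18-[(3S,4S)-3,4-bis(TBS-oxy)-2,6,6-trimethylcyclohex-1-en-1-yl]-3,7,12,16-tetramethyloctadeca-3,5,7,9,11,13,15-heptaen-17-yn-2-one, via ylide 34 (not isolated)
Conditions: 27, NaN(SiMe3)2 (1.0 equiv), THF, −78 °C; then 33, −78 °C → rt; then heptane, 80 °C, dark
Reagents that add atoms: none
Why: Wittig reaction: the ylide is formed with exactly one equivalent of a hindered amide base before 33 is added, so it meets only the aldehyde (the conjugated methyl ketone is far less electrophilic); the semi-stabilised ylide gives an E/Z mixture at C11=C12 and the hindered Z isomer should revert to E on heating, iodine being avoided because it would also equilibrate the 9,10 bond.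

Step 23
Reactants: 35 (3E,5E,7E,9E,11E,13E,15E)-18-[(3S,4S)-3,4-bis(TBS-oxy)-2,6,6-trimethylcyclohex-1-en-1-yl]-3,7,12,16-tetramethyloctadeca-3,5,7,9,11,13,15-heptaen-17-yn-2-one; 12 (1R,4S)-4-(TBDPS-oxy)-1,2,2-trimethylcyclopentane-1-carbaldehyde
Product: 37 (4E,6E,8E,10E,12E,14E,16E)-19-[(3S,4S)-3,4-bis(TBS-oxy)-2,6,6-trimethylcyclohex-1-en-1-yl]-1-hydroxy-4,8,13,17-tetramethyl-1-[(1R,4S)-4-(TBDPS-oxy)-1,2,2-trimethylcyclopentyl]nonadeca-4,6,8,10,12,14,16-heptaen-18-yn-3-one (both C6' epimers), via lithium enolate 36 (not isolated)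
Conditions: LiN(i-Pr)2 (1.05 equiv), THF, −78 °C; then 12 (1.2 equiv), −78 → −40 °C; AcOH quench at −78 °C
Reagents that add atoms: none
Why: Directed aldol addition: LiN(i-Pr)2 removes a proton from the C7' methyl group, the only kinetically acidic site of 35, and the enolate adds to the non-enolisable aldehyde 12; the configuration of the new carbinol C6' is irrelevant because it is oxidised in step 24.

Step 24
Reactants: 37 (4E,6E,8E,10E,12E,14E,16E)-19-[(3S,4S)-3,4-bis(TBS-oxy)-2,6,6-trimethylcyclohex-1-en-1-yl]-1-hydroxy-4,8,13,17-tetramethyl-1-[(1R,4S)-4-(TBDPS-oxy)-1,2,2-trimethylcyclopentyl]nonadeca-4,6,8,10,12,14,16-heptaen-18-yn-3-one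
Product: 38 (2Z,4E,6E,8E,10E,12E,14E,16E)-19-[(3S,4S)-3,4-bis(TBS-oxy)-2,6,6-trimethylcyclohex-1-en-1-yl]-3-hydroxy-4,8,13,17-tetramethyl-1-[(1R,4S)-4-(TBDPS-oxy)-1,2,2-trimethylcyclopentyl]nonadeca-2,4,6,8,10,12,14,16-octaen-18-yn-1-one
Conditions: Dess–Martin periodinane, pyridine, CH2Cl2, 0 °C → rt, dark
Reagents that add atoms: none
Why: Dess–Martin oxidation of a β-hydroxy ketone to the 1,3-diketone, a standard use of the reagent that avoids C–C cleavage; pyridine buffers the acetic acid released, which protects the polyene and the allylic silyl ether, and the diketone should settle in the chelated enol conjugated with the chain.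

Step 25
Reactants: 38 (2Z,4E,6E,8E,10E,12E,14E,16E)-19-[(3S,4S)-3,4-bis(TBS-oxy)-2,6,6-trimethylcyclohex-1-en-1-yl]-3-hydroxy-4,8,13,17-tetramethyl-1-[(1R,4S)-4-(TBDPS-oxy)-1,2,2-trimethylcyclopentyl]nonadeca-2,4,6,8,10,12,14,16-octaen-18-yn-1-one
Product: 39 (2Z,4E,6E,8E,10E,12E,14E,16E)-19-[(3S,4S)-3,4-dihydroxy-2,6,6-trimethylcyclohex-1-en-1-yl]-3-hydroxy-1-[(1R,4S)-4-hydroxy-1,2,2-trimethylcyclopentyl]-4,8,13,17-tetramethylnonadeca-2,4,6,8,10,12,14,16-octaen-18-yn-1-one (CNP0114063.1)
Conditions: Bu4NF (6 equiv), THF, 0 °C → rt, dark; aqueous work-up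
Reagents that add atoms: none
Why: Fluoride-induced cleavage of the three silyl ethers, driven by Si–F bond formation; the diketone is only deprotonated under these conditions and is recovered on mild work-up, and no stereocentre or double bond is affected.

## Compound list

1 | (1R,3S)-1,2,2-trimethylcyclopentane-1,3-dicarboxylic acid, (1R,3S)-camphoric acid | OC(=O)[C@]1(C)CC[C@H](C(=O)O)C1(C)C | starting material
2 | dimethyl (1R,3S)-1,2,2-trimethylcyclopentane-1,3-dicarboxylate | COC(=O)[C@]1(C)CC[C@H](C(=O)OC)C1(C)C | intermediate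
3 | (1S,3R)-3-(methoxycarbonyl)-2,2,3-trimethylcyclopentane-1-carboxylic acid | COC(=O)[C@]1(C)CC[C@H](C(=O)O)C1(C)C | intermediate
4 | {[(1S,3R)-3-(methoxycarbonyl)-2,2,3-trimethylcyclopentane-1-carbonyl]oxy}lead triacetate (not isolated) | COC(=O)[C@]1(C)CC[C@H](C(=O)O[Pb](OC(C)=O)(OC(C)=O)OC(C)=O)C1(C)C | intermediate
5 | methyl (1R)-1,2,2-trimethylcyclopent-3-ene-1-carboxylate | COC(=O)[C@]1(C)CC=CC1(C)C | intermediate
6 | [(1R)-1,2,2-trimethylcyclopent-3-en-1-yl]methanol | OC[C@]1(C)CC=CC1(C)C | intermediate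
7 | tert-butyldimethyl{[(1R)-1,2,2-trimethylcyclopent-3-en-1-yl]methoxy}silane | CC(C)(C)[Si](C)(C)OC[C@]1(C)CC=CC1(C)C | intermediate
8 | 9-[(1S,3R)-3-({[tert-butyl(dimethyl)silyl]oxy}methyl)-3,4,4-trimethylcyclopentyl]-9-borabicyclo[3.3.1]nonane (not isolated) | CC(C)(C)[Si](C)(C)OC[C@]1(C)C[C@@H](B2C3CCCC2CCC3)CC1(C)C | intermediate
9 | (1S,3R)-3-({[tert-butyl(dimethyl)silyl]oxy}methyl)-3,4,4-trimethylcyclopentan-1-ol | CC(C)(C)[Si](C)(C)OC[C@]1(C)C[C@@H](O)CC1(C)C | intermediate
10 | tert-butyl{[(1S,3R)-3-({[tert-butyl(dimethyl)silyl]oxy}methyl)-3,4,4-trimethylcyclopentyl]oxy}diphenylsilane | CC(C)(C)[Si](C)(C)OC[C@]1(C)C[C@@H](O[Si](c2ccccc2)(c2ccccc2)C(C)(C)C)CC1(C)C | intermediate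
11 | [(1R,4S)-4-{[tert-butyl(diphenyl)silyl]oxy}-1,2,2-trimethylcyclopentyl]methanol | OC[C@]1(C)C[C@@H](O[Si](c2ccccc2)(c2ccccc2)C(C)(C)C)CC1(C)C | intermediate
12 | (1R,4S)-4-{[tert-butyl(diphenyl)silyl]oxy}-1,2,2-trimethylcyclopentane-1-carbaldehyde | O=C[C@]1(C)C[C@@H](O[Si](c2ccccc2)(c2ccccc2)C(C)(C)C)CC1(C)C | intermediate
13 | 2,6,6-trimethylcyclohex-2-ene-1,4-dione, ketoisophorone | CC1=CC(=O)CC(C)(C)C1=O | starting material
14 | 1,3,3-trimethyl-7-oxabicyclo[4.1.0]heptane-2,5-dione, racemic (not isolated) | CC12OC1C(=O)CC(C)(C)C2=O | intermediate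
15 | 2-hydroxy-3,5,5-trimethylcyclohex-2-ene-1,4-dione | CC1=C(O)C(=O)CC(C)(C)C1=O | intermediate
16 | 2-methoxy-3,5,5-trimethylcyclohex-2-ene-1,4-dione | COC1=C(C)C(=O)C(C)(C)CC1=O | intermediate
17 | (4S)-4-hydroxy-3-methoxy-2,6,6-trimethylcyclohex-2-en-1-one | COC1=C(C)C(=O)C(C)(C)C[C@@H]1O | intermediate
18 | (4S)-4-{[tert-butyl(dimethyl)silyl]oxy}-3-methoxy-2,6,6-trimethylcyclohex-2-en-1-one | COC1=C(C)C(=O)C(C)(C)C[C@@H]1O[Si](C)(C)C(C)(C)C | intermediate
19 | (2E)-3-methylpent-2-en-4-yn-1-ol | C#C/C(C)=C/CO | starting material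
20 | lithium (2E)-5-lithio-3-methylpent-2-en-4-yn-1-olate (not isolated) | [Li]C#C/C(C)=C/CO[Li] | intermediate
21 | (4S)-4-{[tert-butyl(dimethyl)silyl]oxy}-1-[(3E)-5-hydroxy-3-methylpent-3-en-1-yn-1-yl]-3-methoxy-2,6,6-trimethylcyclohex-2-en-1-ol, both C1 epimers (not isolated) | COC1=C(C)C(O)(C#C/C(C)=C/CO)C(C)(C)C[C@@H]1O[Si](C)(C)C(C)(C)C | intermediate
22 | (6S)-6-{[tert-butyl(dimethyl)silyl]oxy}-3-[(3E)-5-hydroxy-3-methylpent-3-en-1-yn-1-yl]-2,4,4-trimethylcyclohex-2-en-1-one | CC1=C(C#C/C(C)=C/CO)C(C)(C)C[C@H](O[Si](C)(C)C(C)(C)C)C1=O | intermediate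
23 | (1S,6S)-6-{[tert-butyl(dimethyl)silyl]oxy}-3-[(3E)-5-hydroxy-3-methylpent-3-en-1-yn-1-yl]-2,4,4-trimethylcyclohex-2-en-1-ol | CC1=C(C#C/C(C)=C/CO)C(C)(C)C[C@H](O[Si](C)(C)C(C)(C)C)[C@H]1O | intermediate
24 | tert-butyl({(2E)-5-[(3S,4S)-3,4-bis({[tert-butyl(dimethyl)silyl]oxy})-2,6,6-trimethylcyclohex-1-en-1-yl]-3-methylpent-2-en-4-yn-1-yl}oxy)dimethylsilane | CC1=C(C#C/C(C)=C/CO[Si](C)(C)C(C)(C)C)C(C)(C)C[C@H](O[Si](C)(C)C(C)(C)C)[C@H]1O[Si](C)(C)C(C)(C)C | intermediate
25 | (2E)-5-[(3S,4S)-3,4-bis({[tert-butyl(dimethyl)silyl]oxy})-2,6,6-trimethylcyclohex-1-en-1-yl]-3-methylpent-2-en-4-yn-1-ol | CC1=C(C#C/C(C)=C/CO)C(C)(C)C[C@H](O[Si](C)(C)C(C)(C)C)[C@H]1O[Si](C)(C)C(C)(C)C | intermediate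
26 | (3S,4S)-1-[(3E)-5-bromo-3-methylpent-3-en-1-yn-1-yl]-3,4-bis({[tert-butyl(dimethyl)silyl]oxy})-2,6,6-trimethylcyclohex-1-ene (not isolated) | CC1=C(C#C/C(C)=C/CBr)C(C)(C)C[C@H](O[Si](C)(C)C(C)(C)C)[C@H]1O[Si](C)(C)C(C)(C)C | intermediate
27 | {(2E)-5-[(3S,4S)-3,4-bis({[tert-butyl(dimethyl)silyl]oxy})-2,6,6-trimethylcyclohex-1-en-1-yl]-3-methylpent-2-en-4-yn-1-yl}triphenylphosphonium bromide | CC1=C(C#C/C(C)=C/C[P+](c2ccccc2)(c2ccccc2)c2ccccc2)C(C)(C)C[C@H](O[Si](C)(C)C(C)(C)C)[C@H]1O[Si](C)(C)C(C)(C)C.[Br-] | intermediate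
28 | (3E)-5-hydroxy-3-methylpent-3-en-2-one | CC(=O)/C(C)=C/CO | intermediate
29 | (3E)-5-bromo-3-methylpent-3-en-2-one (not isolated) | CC(=O)/C(C)=C/CBr | intermediate
30 | [(2E)-3-methyl-4-oxopent-2-en-1-yl]triphenylphosphonium bromide | CC(=O)/C(C)=C/C[P+](c1ccccc1)(c1ccccc1)c1ccccc1.[Br-] | intermediate
31 | (2E,4E,6E)-2,7-dimethylocta-2,4,6-trienedial | O=C/C(C)=C/C=C/C=C(C)/C=O | starting material
32 | (3E)-3-methyl-5-(triphenylphosphoranylidene)pent-3-en-2-one (not isolated) | CC(=O)/C(C)=C/C=P(c1ccccc1)(c1ccccc1)c1ccccc1 | intermediate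
33 | (2E,4E,6E,8E,10E)-2,7,11-trimethyl-12-oxotrideca-2,4,6,8,10-pentaenal | CC(=O)/C(C)=C/C=C/C(C)=C/C=C/C=C(C)/C=O | intermediate
34 | ylide of 27, {(2E)-5-[(3S,4S)-3,4-bis({[tert-butyl(dimethyl)silyl]oxy})-2,6,6-trimethylcyclohex-1-en-1-yl]-3-methylpent-2-en-4-yn-1-ylidene}triphenylphosphorane (not isolated) | CC1=C(C#C/C(C)=C/C=P(c2ccccc2)(c2ccccc2)c2ccccc2)C(C)(C)C[C@H](O[Si](C)(C)C(C)(C)C)[C@H]1O[Si](C)(C)C(C)(C)C | intermediate
35 | (3E,5E,7E,9E,11E,13E,15E)-18-[(3S,4S)-3,4-bis({[tert-butyl(dimethyl)silyl]oxy})-2,6,6-trimethylcyclohex-1-en-1-yl]-3,7,12,16-tetramethyloctadeca-3,5,7,9,11,13,15-heptaen-17-yn-2-one | CC1=C(C#C/C(C)=C/C=C/C(C)=C/C=C/C=C(C)/C=C/C=C(C)/C(C)=O)C(C)(C)C[C@H](O[Si](C)(C)C(C)(C)C)[C@H]1O[Si](C)(C)C(C)(C)C | intermediate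
36 | lithium enolate of 35 at C7'–C8' (not isolated) | CC1=C(C#C/C(C)=C/C=C/C(C)=C/C=C/C=C(C)/C=C/C=C(C)/C(=C)O[Li])C(C)(C)C[C@H](O[Si](C)(C)C(C)(C)C)[C@H]1O[Si](C)(C)C(C)(C)C | intermediate
37 | (4E,6E,8E,10E,12E,14E,16E)-19-[(3S,4S)-3,4-bis({[tert-butyl(dimethyl)silyl]oxy})-2,6,6-trimethylcyclohex-1-en-1-yl]-1-[(1R,4S)-4-{[tert-butyl(diphenyl)silyl]oxy}-1,2,2-trimethylcyclopentyl]-1-hydroxy-4,8,13,17-tetramethylnonadeca-4,6,8,10,12,14,16-heptaen-18-yn-3-one, both C6' epimers | CC1=C(C#C/C(C)=C/C=C/C(C)=C/C=C/C=C(C)/C=C/C=C(C)/C(=O)CC(O)[C@]2(C)C[C@@H](O[Si](c3ccccc3)(c3ccccc3)C(C)(C)C)CC2(C)C)C(C)(C)C[C@H](O[Si](C)(C)C(C)(C)C)[C@H]1O[Si](C)(C)C(C)(C)C | intermediate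
38 | (2Z,4E,6E,8E,10E,12E,14E,16E)-19-[(3S,4S)-3,4-bis({[tert-butyl(dimethyl)silyl]oxy})-2,6,6-trimethylcyclohex-1-en-1-yl]-1-[(1R,4S)-4-{[tert-butyl(diphenyl)silyl]oxy}-1,2,2-trimethylcyclopentyl]-3-hydroxy-4,8,13,17-tetramethylnonadeca-2,4,6,8,10,12,14,16-octaen-18-yn-1-one | CC1=C(C#C/C(C)=C/C=C/C(C)=C/C=C/C=C(C)/C=C/C=C(C)/C(O)=C/C(=O)[C@]2(C)C[C@@H](O[Si](c3ccccc3)(c3ccccc3)C(C)(C)C)CC2(C)C)C(C)(C)C[C@H](O[Si](C)(C)C(C)(C)C)[C@H]1O[Si](C)(C)C(C)(C)C | intermediate
39 | (2Z,4E,6E,8E,10E,12E,14E,16E)-19-[(3S,4S)-3,4-dihydroxy-2,6,6-trimethylcyclohex-1-en-1-yl]-3-hydroxy-1-[(1R,4S)-4-hydroxy-1,2,2-trimethylcyclopentyl]-4,8,13,17-tetramethylnonadeca-2,4,6,8,10,12,14,16-octaen-18-yn-1-one, CNP0114063.1 | CC1=C(C#C/C(C)=C/C=C/C(C)=C/C=C/C=C(C)/C=C/C=C(C)/C(O)=C/C(=O)[C@]2(C)C[C@@H](O)CC2(C)C)C(C)(C)C[C@H](O)[C@H]1O | target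

## Step count and least certain steps

Total: 25 steps. Longest linear sequence: 13 steps (13 → 39 through steps 10–18 and 22–25). The ring B branch from 1 is 12 steps long (steps 1–9 and 23–25).

**Step 3 (key step).** The most likely failure is over-oxidation of the C2' radical to a cation before copper captures it. That would be followed by a methyl shift from C1' or by capture as an acetate, and the alkene would be lost. Fallback: a radical decarboxylation that never passes through a cation, starting from 3 and returning at 5. Acid 3 is converted with (COCl)2 and then sodium pyridine-2-thiolate 1-oxide into the Barton ester, methyl (1R,3S)-1,2,2-trimethyl-3-{[(2-thioxopyridin-1(2H)-yl)oxy]carbonyl}cyclopentane-1-carboxylate F1. Photolysis of F1 with diphenyl diselenide gives methyl (1R)-1,2,2-trimethyl-3-(phenylselanyl)cyclopentane-1-carboxylate F2. Oxidation with H2O2 and syn elimination of the selenoxide, which can only take a hydrogen from C3', gives 5.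

**Step 6.** The most likely failure is poor facial selectivity of the borane addition, because the two faces differ only by methyl versus silyloxymethyl on the remote C5'. Some loss of regioselectivity is also possible. Fallback: correction by inversion, starting from 7 and returning at 9. The hydroboration mixture is separated and the C3' epimer, (1R,3R)-3-({[tert-butyl(dimethyl)silyl]oxy}methyl)-3,4,4-trimethylcyclopentan-1-ol F3, is inverted by a Mitsunobu reaction with 4-nitrobenzoic acid, PPh3 and diisopropyl azodicarboxylate. This gives (1S,3R)-3-({[tert-butyl(dimethyl)silyl]oxy}methyl)-3,4,4-trimethylcyclopentyl 4-nitrobenzoate F4, and methanolysis with K2CO3 in MeOH gives 9.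

**Step 12.** The most likely failure is incomplete enantioselection, since the two flanks of the ketone are both ring carbons. Fallback: resolution, starting from 16 and returning at 17. Reduction with NaBH4 and CeCl3·7H2O gives racemic 4-hydroxy-3-methoxy-2,6,6-trimethylcyclohex-2-en-1-one F5. A lipase with vinyl acetate is expected to acylate the R enantiomer, giving (1R)-2-methoxy-3,5,5-trimethyl-4-oxocyclohex-2-en-1-yl acetate F6, which is separated from unreacted 17.

**Step 22.** The most likely failures are loss of geometric control (Z at the new 11,12 bond, stereomutation of the 9,10 bond through the delocalised ylide) and proton transfer from the methyl ketone of 33 to the ylide. Fallback: a Horner–Wadsworth–Emmons olefination, starting from bromide 26 (isolated in this variant) and returning at 35. Arbuzov reaction of 26 with P(OEt)3 gives diethyl {(2E)-5-[(3S,4S)-3,4-bis({[tert-butyl(dimethyl)silyl]oxy})-2,6,6-trimethylcyclohex-1-en-1-yl]-3-methylpent-2-en-4-yn-1-yl}phosphonate F7. Its anion (NaN(SiMe3)2, THF, −78 °C) should add to 33 with high E selectivity and give 35 without a thermal isomerisation.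

**Step 23.** The most likely failure is slow addition to the doubly flanked aldehyde, which leaves time for proton transfer, retro-aldol reaction or degradation of the long polyenone under strongly basic conditions. Fallback: form the diketone on small fragments and join the polyene afterwards, starting from 28 and 12 and returning at 38.

- Silylation of 28 (TBSCl, imidazole) gives (3E)-5-{[tert-butyl(dimethyl)silyl]oxy}-3-methylpent-3-en-2-one F8.
- Its lithium enolate adds to 12 to give (4E)-1-[(1R,4S)-4-{[tert-butyl(diphenyl)silyl]oxy}-1,2,2-trimethylcyclopentyl]-6-{[tert-butyl(dimethyl)silyl]oxy}-1-hydroxy-4-methylhex-4-en-3-one F9.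
- Dess–Martin oxidation gives (2Z,4E)-1-[(1R,4S)-4-{[tert-butyl(diphenyl)silyl]oxy}-1,2,2-trimethylcyclopentyl]-6-{[tert-butyl(dimethyl)silyl]oxy}-3-hydroxy-4-methylhexa-2,4-dien-1-one F10.
- HF·pyridine frees (2Z,4E)-1-[(1R,4S)-4-{[tert-butyl(diphenyl)silyl]oxy}-1,2,2-trimethylcyclopentyl]-3,6-dihydroxy-4-methylhexa-2,4-dien-1-one F11.
- Bromination and quaternisation as in step 18 give [(2E,4Z)-6-[(1R,4S)-4-{[tert-butyl(diphenyl)silyl]oxy}-1,2,2-trimethylcyclopentyl]-4-hydroxy-3-methyl-6-oxohexa-2,4-dien-1-yl]triphenylphosphonium bromide F12.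
- Separately, ylide 34 and an excess of 31 give (2E,4E,6E,8E,10E)-13-[(3S,4S)-3,4-bis({[tert-butyl(dimethyl)silyl]oxy})-2,6,6-trimethylcyclohex-1-en-1-yl]-2,7,11-trimethyltrideca-2,4,6,8,10-pentaen-12-ynal F13.
- Wittig reaction of F12 (two equivalents of NaN(SiMe3)2, the first taken up by the diketone) with F13 gives 38.

## Further compounds

F1 | step 3 | methyl (1R,3S)-1,2,2-trimethyl-3-{[(2-thioxopyridin-1(2H)-yl)oxy]carbonyl}cyclopentane-1-carboxylate | COC(=O)[C@]1(C)CC[C@H](C(=O)On2ccccc2=S)C1(C)C
F2 | step 3 | methyl (1R)-1,2,2-trimethyl-3-(phenylselanyl)cyclopentane-1-carboxylate, both C3 epimers | COC(=O)[C@]1(C)CCC([Se]c2ccccc2)C1(C)C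
F3 | step 6 | (1R,3R)-3-({[tert-butyl(dimethyl)silyl]oxy}methyl)-3,4,4-trimethylcyclopentan-1-ol | CC(C)(C)[Si](C)(C)OC[C@]1(C)C[C@H](O)CC1(C)C
F4 | step 6 | (1S,3R)-3-({[tert-butyl(dimethyl)silyl]oxy}methyl)-3,4,4-trimethylcyclopentyl 4-nitrobenzoate | CC(C)(C)[Si](C)(C)OC[C@]1(C)C[C@@H](OC(=O)c2ccc(cc2)[N+](=O)[O-])CC1(C)C
F5 | step 12 | racemic 4-hydroxy-3-methoxy-2,6,6-trimethylcyclohex-2-en-1-one | COC1=C(C)C(=O)C(C)(C)CC1O
F6 | step 12 | (1R)-2-methoxy-3,5,5-trimethyl-4-oxocyclohex-2-en-1-yl acetate | COC1=C(C)C(=O)C(C)(C)C[C@H]1OC(C)=O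
F7 | step 22 | diethyl {(2E)-5-[(3S,4S)-3,4-bis({[tert-butyl(dimethyl)silyl]oxy})-2,6,6-trimethylcyclohex-1-en-1-yl]-3-methylpent-2-en-4-yn-1-yl}phosphonate | CC1=C(C#C/C(C)=C/CP(=O)(OCC)OCC)C(C)(C)C[C@H](O[Si](C)(C)C(C)(C)C)[C@H]1O[Si](C)(C)C(C)(C)C
F8 | step 23 | (3E)-5-{[tert-butyl(dimethyl)silyl]oxy}-3-methylpent-3-en-2-one | CC(=O)/C(C)=C/CO[Si](C)(C)C(C)(C)C
F9 | step 23 | (4E)-1-[(1R,4S)-4-{[tert-butyl(diphenyl)silyl]oxy}-1,2,2-trimethylcyclopentyl]-6-{[tert-butyl(dimethyl)silyl]oxy}-1-hydroxy-4-methylhex-4-en-3-one, both C1 epimers | CC(C)(C)[Si](C)(C)OC/C=C(C)/C(=O)CC(O)[C@]1(C)C[C@@H](O[Si](c2ccccc2)(c2ccccc2)C(C)(C)C)CC1(C)C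
F10 | step 23 | (2Z,4E)-1-[(1R,4S)-4-{[tert-butyl(diphenyl)silyl]oxy}-1,2,2-trimethylcyclopentyl]-6-{[tert-butyl(dimethyl)silyl]oxy}-3-hydroxy-4-methylhexa-2,4-dien-1-one | CC(C)(C)[Si](C)(C)OC/C=C(C)/C(O)=C/C(=O)[C@]1(C)C[C@@H](O[Si](c2ccccc2)(c2ccccc2)C(C)(C)C)CC1(C)C
F11 | step 23 | (2Z,4E)-1-[(1R,4S)-4-{[tert-butyl(diphenyl)silyl]oxy}-1,2,2-trimethylcyclopentyl]-3,6-dihydroxy-4-methylhexa-2,4-dien-1-one | OC/C=C(C)/C(O)=C/C(=O)[C@]1(C)C[C@@H](O[Si](c2ccccc2)(c2ccccc2)C(C)(C)C)CC1(C)C
F12 | step 23 | [(2E,4Z)-6-[(1R,4S)-4-{[tert-butyl(diphenyl)silyl]oxy}-1,2,2-trimethylcyclopentyl]-4-hydroxy-3-methyl-6-oxohexa-2,4-dien-1-yl]triphenylphosphonium bromide | [Br-].c1ccccc1[P+](c1ccccc1)(c1ccccc1)C/C=C(C)/C(O)=C/C(=O)[C@]1(C)C[C@@H](O[Si](c2ccccc2)(c2ccccc2)C(C)(C)C)CC1(C)C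
F13 | step 23 | (2E,4E,6E,8E,10E)-13-[(3S,4S)-3,4-bis({[tert-butyl(dimethyl)silyl]oxy})-2,6,6-trimethylcyclohex-1-en-1-yl]-2,7,11-trimethyltrideca-2,4,6,8,10-pentaen-12-ynal | CC1=C(C#C/C(C)=C/C=C/C(C)=C/C=C/C=C(C)/C=O)C(C)(C)C[C@H](O[Si](C)(C)C(C)(C)C)[C@H]1O[Si](C)(C)C(C)(C)C
A1 | alternative 1 | 3,4,3'-tris-O-(tert-butyldimethylsilyl) ether of 39 | CC1=C(C#C/C(C)=C/C=C/C(C)=C/C=C/C=C(C)/C=C/C=C(C)/C(O)=C/C(=O)[C@]2(C)C[C@@H](O[Si](C)(C)C(C)(C)C)CC2(C)C)C(C)(C)C[C@H](O[Si](C)(C)C(C)(C)C)[C@H]1O[Si](C)(C)C(C)(C)C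
A2 | alternative 1 | (1E,3E,5E,7E,9E)-3,8-dimethyl-1,10-bis(tributylstannyl)deca-1,3,5,7,9-pentaene | CCCC[Sn](CCCC)(CCCC)/C=C/C(C)=C/C=C/C=C(C)/C=C/[Sn](CCCC)(CCCC)CCCC
A3 | alternative 1 | (3S,4S)-3,4-bis({[tert-butyl(dimethyl)silyl]oxy})-1-[(3E)-4-iodo-3-methylbut-3-en-1-yn-1-yl]-2,6,6-trimethylcyclohex-1-ene | CC1=C(C#C/C(C)=C/I)C(C)(C)C[C@H](O[Si](C)(C)C(C)(C)C)[C@H]1O[Si](C)(C)C(C)(C)C
A4 | alternative 1 | (2Z,4E)-1-[(1R,4S)-4-{[tert-butyl(dimethyl)silyl]oxy}-1,2,2-trimethylcyclopentyl]-3-hydroxy-5-iodo-4-methylpenta-2,4-dien-1-one | I/C=C(C)/C(O)=C/C(=O)[C@]1(C)C[C@@H](O[Si](C)(C)C(C)(C)C)CC1(C)C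
A5 | alternative 2 | (2E)-5-[(3S,4S)-3,4-bis({[tert-butyl(dimethyl)silyl]oxy})-2,6,6-trimethylcyclohex-1-en-1-yl]-3-methylpent-2-en-4-yn-1-ol, identical with 25 | CC1=C(C#C/C(C)=C/CO)C(C)(C)C[C@H](O[Si](C)(C)C(C)(C)C)[C@H]1O[Si](C)(C)C(C)(C)C
A6 | alternative 2 | (3S,4S)-3,4-bis({[tert-butyl(dimethyl)silyl]oxy})-2,6,6-trimethylcyclohex-1-en-1-yl trifluoromethanesulfonate | CC1=C(OS(=O)(=O)C(F)(F)F)C(C)(C)C[C@H](O[Si](C)(C)C(C)(C)C)[C@H]1O[Si](C)(C)C(C)(C)C
A7 | alternative 3 | 3,4,3',8'-tetrakis-O-(tert-butyldimethylsilyl) derivative of 39, the 8'-oxygen as silyl enol ether | CC1=C(C#C/C(C)=C/C=C/C(C)=C/C=C/C=C(C)/C=C/C=C(C)/C(O[Si](C)(C)C(C)(C)C)=C/C(=O)[C@]2(C)C[C@@H](O[Si](C)(C)C(C)(C)C)CC2(C)C)C(C)(C)C[C@H](O[Si](C)(C)C(C)(C)C)[C@H]1O[Si](C)(C)C(C)(C)C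
A8 | alternative 3 | {(2E,4E,6E)-9-[(3S,4S)-3,4-bis({[tert-butyl(dimethyl)silyl]oxy})-2,6,6-trimethylcyclohex-1-en-1-yl]-3,7-dimethylnona-2,4,6-trien-8-yn-1-yl}triphenylphosphonium bromide | CC1=C(C#C/C(C)=C/C=C/C(C)=C/C[P+](c2ccccc2)(c2ccccc2)c2ccccc2)C(C)(C)C[C@H](O[Si](C)(C)C(C)(C)C)[C@H]1O[Si](C)(C)C(C)(C)C.[Br-]
A9 | alternative 3 | (2E,4E,6E,8Z)-8-{[tert-butyl(dimethyl)silyl]oxy}-10-[(1R,4S)-4-{[tert-butyl(dimethyl)silyl]oxy}-1,2,2-trimethylcyclopentyl]-3,7-dimethyl-10-oxodeca-2,4,6,8-tetraenal | O=C/C=C(C)/C=C/C=C(C)/C(O[Si](C)(C)C(C)(C)C)=C/C(=O)[C@]1(C)C[C@@H](O[Si](C)(C)C(C)(C)C)CC1(C)C
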